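## Analysis of the target

Locants used throughout: C1 is the furyl-bearing CH, C2 the ring B CH2, C3=C4 the ring B alkene, C5 the quaternary carbon carrying C19H2–O, C6 a CH2, C7 the acetoxy carbon, C8 the carbon carrying the exocyclic methylene C17, C9 the methyl-bearing quaternary carbon, C10 the ring-fusion CH, C11 a CH2, C12 the ketone, C13 and C16 the furan carbons bonded to C12 and C1, C18 the lactone carbonyl on C4.

The skeleton is a trans-fused decalin (ring A: C5–C10; ring B: C1–C5, C10). A γ-lactone (C4–C18–O–C19–C5) is fused to ring B. A seven-membered ketone ring C (C1, C10, C9, C11, C12, C13, C16) is fused to a furan. The five stereocentres are (1R,5S,7S,9R,10R). C19 is anti to H-10 (trans fusion), the C9 methyl is syn-diaxial to C19, H-1 is anti to H-10, and the C7 acetate is equatorial. C5 and C9 are quaternary and flank C10, so C5–C10–C9–C1 is a crowded contiguous array. Sensitive groups are the furan (acid, oxidants, electrophiles), the allylic acetate next to the exocyclic alkene, and the unsaturated lactone. The strategy rests on ring B: its only alkene, C3=C4, lies between quaternary C5 and the C2–C1 unit, so C5–C10 and C2–C1 are the two σ-bonds of a diene–alkene union that also closes ring A.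

## Retrosynthetic reasoning

**C12–C13 (ring C).** The aryl ketone 29 is opened to the acid 27. C13 is the only furan carbon that the C12 acyl group can reach, because C1 and C9 hold the two arms side by side on the decalin. The forward step is an intramolecular Friedel–Crafts acylation. It must close a seven-membered ring at a furan β-position without touching the free α-position C15 or the allylic acetate.

**Lactone and masking groups.** The C19–O–C18 lactone and the C12 acid of 27 are traced back to the cycloadduct 25, with C12 and C18 as tert-butyl esters and C19–OH as a silyl ether. One acid treatment should remove all three, and the C19 hydroxyl, held next to C18 on C5/C4, lactonises.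

**C5–C10 and C2–C1 (rings A and B).** Cutting both bonds of 25 gives the triene 24: a C4-ester diene (C5=C4–C3=C2) tethered through C6–C9 to an E-2-vinylfuran (C10=C1). This removes two rings and three stereocentres (C1, C5, C10) at once and leaves only C7 and C9 to be made beforehand. No other pair of bonds in the target does this. The forward cycloaddition has to give the trans ring fusion on one diene face.

**C7–O and C7–C8.** The acetate 24 comes from the alcohol 23, and 23 from the alkenyl triflate 12 and the aldehyde 22 by a chromium-mediated addition. The cut is convergent and places the exocyclic methylene directly. The organochromium species is non-basic, which the enolisable β,γ-unsaturated aldehyde 22 needs. The C4 ester is carried as tert-butyl rather than methyl, because C6 is cis to C18 on the C4=C5 bond and a C7 hydroxyl could otherwise lactonise onto C18.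

**Triflate fragment.** The C10=C1 alkene of 12 is cut to the aldehyde 9 and the phosphonate 11 (from 10), an E-selective olefination. The C8 triflate derives from a methyl ketone (7 from 6), and 9 comes from 7 through 8. The C9–C11 bond of 6 is cut to the chiral enamine 3 and the bromoacetate 4. The asymmetric alkylation sets the only stereocentre of this fragment, and 3 comes from 1 and 2.

**Aldehyde fragment.** The C5–C6 bond of 22 (through the acetal 20) is cut to the iodide 19, a cross-coupling that keeps the alkene geometry. 19 comes from 16 by oxidation of C18 (17, 18). The tetrasubstituted alkene of 16, with its C4–C3 bond and C5–I bond, comes from anti addition of a vinylmagnesium halide across the alkyne of 14 (from 13), directed by the C18 alkoxide. Anti addition places C6 (through iodine) trans to the vinyl group and cis to C18, which puts the tether on the outside position of the diene.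

## Alternatives that were turned down

**Alternative 1: ring A closed last at C7–C8.** The cut is the C7–C8 bond. In the forward step the seco iodo aldehyde A2 undergoes an intramolecular Nozaki–Hiyama–Kishi reaction to the C7 alcohol A1, which is then acetylated. For it: the ring closure is mild, late and intramolecular, and may well be more diastereoselective at C7 than the intermolecular coupling used here; it also avoids any heated step. Against it: A2 already contains rings B and C, the lactone and the stereocentres C1, C5, C9 and C10. The hard part of the molecule, two quaternary carbons around C10 with a trans relationship, is therefore left unsolved and needs its own annulation. The C7 configuration would be set by the substrate only. The chosen route uses the same chromium chemistry early and convergently and lets one cycloaddition build the congested core.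

**Alternative 2: radical cascade for lactone and ring B.** The cuts are C18–C4 and C3–C2. In the forward step an alkoxycarbonyl radical from the selenocarbonate A4 adds 5-exo to the C5 alkyne, the vinyl radical at C3 closes ring B 6-endo onto the furylvinyl CH2, and hydrogen transfer to C1 gives A3. For it: neutral conditions at moderate temperature, the lactone and the conjugated C3=C4 alkene appear together, and C5 is already fixed; on mildness it is stronger than a thermal cycloaddition. Against it: C1 is set by hydrogen delivery to a planar furfuryl radical, which has no geometric guarantee. A 1,5-hydrogen shift of the vinyl radical competes. A4 is a ring A cyclohexane with the contiguous C5, C10 and C9 centres already in place, and it must be made first, which is long. The chosen step sets C1, C5 and C10 together, with C1 fixed by alkene geometry.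

**Alternative 3: furan 1,6-addition closing ring C.** The cut is C1–C16. In the forward step a Lewis acid activates the dienyl lactone A6 and C16 of the tethered 3-substituted furan adds to C1, giving the dithiolane A5; the dithiolane is then removed. For it: the bond forms at the nucleophilic α-position of the furan, which is electronically better than the β-acylation used here. Against it: C12 must be masked, since an acyl group would deactivate the furan, and the dithiolane must then be removed beside a furan and two alkenes. C1 is set without a reliable control element. Reprotonation of the dienolate may leave the alkene out of conjugation. The decalin A6 with C5, C9 and C10 still has to be built. The chosen route compensates for the less reactive β-position by geometry (only C13 is reachable) and needs no ketone protecting group.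

Key step: step 17

## Assumptions

- In step 2 the L-valine auxiliary in toluene/HMPA, and in step 15 the (R)-oxazoline–sulfonamide ligand, are taken to deliver the configurations drawn. If the sense is opposite, the enantiomeric auxiliary or ligand is used.
- (1,3-Dioxolan-2-ylmethyl)zinc bromide, vinylmagnesium chloride and the triflating and tert-butylating reagents are used as purchased. Compound 2 is freed from its commercial hydrochloride.

## Route

Step 1
Reactants: 1 methyl 2-methyl-3-oxobutanoate; 2 L-valine tert-butyl ester
Product: 3 methyl (2Z)-3-{[(2S)-1-tert-butoxy-3-methyl-1-oxobutan-2-yl]amino}-2-methylbut-2-enoate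
Conditions: BF3·OEt2 (cat.), toluene, reflux, Dean–Stark
Reagents that add atoms: none
Why: Condensation of the amine with the ketone of a β-keto ester gives the conjugated enamino ester, held in the Z form by an N–H···O=C hydrogen bond; water removal drives it and the valine centre is untouched.

Step 2
Reactants: 3 enamino ester; 4 tert-butyl bromoacetate
Product: 6 4-tert-butyl 1-methyl (2S)-2-acetyl-2-methylbutanedioate, via alkylated ketimine 5 (not isolated)
Conditions: LiN(iPr)2, toluene, −78 °C; HMPA (1 equiv); 4, −78 → −55 °C; then aq. citric acid, rt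
Reagents that add atoms: water, O
Why: Asymmetric alkylation of the chiral lithio-enamine of an α-alkyl β-keto ester, a known way to acyclic quaternary centres; lithium is chelated by the nitrogen and the valine ester carbonyl, the isopropyl group shields one face and the bromoacetate attacks C9 from the other (SN2), which sets C9. Mild aqueous acid hydrolyses the ketimine and returns 2.

Step 3
Reactants: 6 keto diester
Product: 7 4-tert-butyl 1-methyl (2S)-2-methyl-2-{1-[(trifluoromethylsulfonyl)oxy]ethenyl}butanedioate
Conditions: KN(SiMe3)2, THF, −78 °C; N-(5-chloro-2-pyridyl)bis(trifluoromethanesulfonimide), −78 °C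
Reagents that add atoms: N-(5-chloro-2-pyridyl)bis(trifluoromethanesulfonimide), O=S(=O)(N(c1ccc(Cl)cn1)S(=O)(=O)C(F)(F)F)C(F)(F)F
Why: Kinetic enolisation followed by O-triflation; the ketone can enolise only towards its methyl group because C9 is quaternary, and trapping at −78 °C forestalls attack of the enolate on the tert-butyl ester.

Step 4
Reactants: 7 alkenyl triflate diester
Product: 8 tert-butyl (3R)-3-(hydroxymethyl)-3-methyl-4-[(trifluoromethylsulfonyl)oxy]pent-4-enoate
Conditions: iBu2AlH (2.2 equiv), CH2Cl2, −78 °C; aq. potassium sodium tartrate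
Reagents that add atoms: none
Why: Hydride reduction of an ester; the methyl ester is reduced well before the tert-butyl ester at low temperature and the alkenyl triflate is inert to the aluminium hydride.

Step 5
Reactants: 8 alcohol
Product: 9 tert-butyl (3S)-3-formyl-3-methyl-4-[(trifluoromethylsulfonyl)oxy]pent-4-enoate
Conditions: Dess–Martin periodinane, NaHCO3, CH2Cl2, rt
Reagents that add atoms: none
Why: Buffered periodinane oxidation of a primary alcohol; the aldehyde has no α-hydrogen, so C9 cannot epimerise.

Step 6
Reactants: 10 furan-2-ylmethanol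
Product: 11 diethyl (furan-2-ylmethyl)phosphonate
Conditions: P(OEt)3, ZnI2, toluene, reflux
Reagents that add atoms: triethyl phosphite, CCOP(OCC)OCC
Why: Lewis-acid mediated Michaelis–Arbuzov-type phosphonylation of a heteroarylmethyl alcohol: exchange to the furfuryl phosphite and ZnI2-promoted C–O to C–P rearrangement through the stabilised furfuryl cation.

Step 7
Reactants: 9 aldehyde; 11 phosphonate
Product: 12 tert-butyl (3R,4E)-5-(furan-2-yl)-3-methyl-3-{1-[(trifluoromethylsulfonyl)oxy]ethenyl}pent-4-enoate
Conditions: NaN(SiMe3)2, THF, −78 °C → rt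
Reagents that add atoms: none
Why: Horner–Wadsworth–Emmons olefination with a semi-stabilised phosphonate; reversible addition to the hindered, non-enolisable aldehyde and syn elimination should give the E-alkene C10=C1, and the phosphonate anion is not basic enough to eliminate the triflate.

Step 8
Reactants: 13 but-2-yne-1,4-diol
Product: 14 4-{[tert-butyl(dimethyl)silyl]oxy}but-2-yn-1-ol
Conditions: NaH (1.0 equiv), THF, 0 °C; tBuMe2SiCl (1.0 equiv), rt
Reagents that add atoms: tert-butyldimethylsilyl chloride, CC(C)(C)[Si](C)(C)Cl
Why: Monosilylation of a symmetric diol through its sparingly soluble mono-sodium alkoxide, which reacts once.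

Step 9
Reactants: 14 monosilyl ether
Product: 16 (2Z)-4-{[tert-butyl(dimethyl)silyl]oxy}-2-ethenyl-3-iodobut-2-en-1-ol, via alkenylmagnesium chelate 15 (not isolated)
Conditions: CH2=CHMgCl (3.5 equiv), THF, reflux; then I2, −78 → 0 °C
Reagents that add atoms: vinylmagnesium chloride, C=C[Mg]Cl; iodine, [I][I]
Why: Hydroxyl-directed anti-carbomagnesiation of a propargylic alcohol: the magnesium alkoxide delivers the vinyl group to the nearer alkyne carbon (C4) and magnesium ends on C5 in a five-membered chelate. Iodinolysis with retention gives the tetrasubstituted Z-iodide, with iodine (later C6) cis to C18 and trans to the vinyl group.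

Step 10
Reactants: 16 iodo dienol
Product: 17 (2Z)-4-{[tert-butyl(dimethyl)silyl]oxy}-2-ethenyl-3-iodobut-2-enal
Conditions: MnO2 (excess), CH2Cl2, rt
Reagents that add atoms: none
Why: Selective oxidation of an allylic alcohol on MnO2; neutral conditions keep the alkene geometry and the silyl ether.

Step 11
Reactants: 17 iodo dienal
Product: 18 (2Z)-4-{[tert-butyl(dimethyl)silyl]oxy}-2-ethenyl-3-iodobut-2-enoic acid
Conditions: NaClO2, NaH2PO4, 2-methylbut-2-ene, tBuOH/H2O, 0 °C → rt
Reagents that add atoms: sodium chlorite, [Na+].[O-]Cl=O
Why: Pinnick oxidation of a conjugated aldehyde; the alkene scavenger removes hypochlorous acid before it can attack the diene.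

Step 12
Reactants: 18 iodo dienoic acid
Product: 19 tert-butyl (2Z)-4-{[tert-butyl(dimethyl)silyl]oxy}-2-ethenyl-3-iodobut-2-enoate
Conditions: tert-butyl 2,2,2-trichloroacetimidate, CH2Cl2/cyclohexane, rt
Reagents that add atoms: tert-butyl 2,2,2-trichloroacetimidate, CC(C)(C)OC(=N)C(Cl)(Cl)Cl
Why: The acid protonates the imidate and the carboxylate captures the tert-butyl cation; no external acid is needed, so the allylic silyl ether survives.

Step 13
Reactants: 19 iodo dienoate
Product: 20 tert-butyl (2E)-3-({[tert-butyl(dimethyl)silyl]oxy}methyl)-4-(1,3-dioxolan-2-yl)-2-ethenylbut-2-enoate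
Conditions: (1,3-dioxolan-2-ylmethyl)zinc bromide (1.5 equiv), Pd(PPh3)4 (5 mol %), THF, 50 °C
Reagents that add atoms: (1,3-dioxolan-2-ylmethyl)zinc bromide, Br[Zn]CC1OCCO1
Why: Negishi coupling of an alkylzinc halide with an activated β-iodo enoate; oxidative addition to zerovalent palladium and reductive elimination proceed with retention, so C6 takes the place of iodine cis to C18.

Step 14
Reactants: 20 dioxolane
Product: 22 tert-butyl (2E)-3-({[tert-butyl(dimethyl)silyl]oxy}methyl)-2-ethenyl-5-oxopent-2-enoate, via collidinium N,O-acetal triflate 21 (not isolated)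
Conditions: Et3SiOTf (2 equiv), 2,4,6-collidine (3 equiv), CH2Cl2, 0 °C; then H2O; used at once
Reagents that add atoms: water, O
Why: Near-neutral acetal cleavage: the silyl triflate opens the dioxolane, collidine traps the oxocarbenium ion as a pyridinium salt, and water releases the aldehyde; no free acid or base is present to move the C4=C5 alkene into conjugation with the aldehyde.

Step 15
Reactants: 12 alkenyl triflate; 22 aldehyde
Product: 23 tert-butyl (2E,5S,7R,8E)-3-({[tert-butyl(dimethyl)silyl]oxy}methyl)-7-(2-tert-butoxy-2-oxoethyl)-2-ethenyl-9-(furan-2-yl)-5-hydroxy-7-methyl-6-methylidenenona-2,8-dienoate (7S,9R in the target locants)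
Conditions: CrCl2 (4 equiv), N-{2-[(4R)-4-isopropyl-4,5-dihydrooxazol-2-yl]-6-methylphenyl}methanesulfonamide (4.4 equiv), Et3N (4.4 equiv), NiCl2 (5 mol %), THF, rt
Reagents that add atoms: none
Why: Nozaki–Hiyama–Kishi coupling: zerovalent nickel inserts into the alkenyl triflate and hands the alkenyl group to trivalent chromium, whose non-basic alkenyl species adds to the enolisable aldehyde and ignores the esters. The chromium-bound chiral sulfonamide selects the aldehyde face and so sets C7 by reagent control.

Step 16
Reactants: 23 triene alcohol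
Product: 24 tert-butyl (2E,5S,7R,8E)-5-acetoxy-3-({[tert-butyl(dimethyl)silyl]oxy}methyl)-7-(2-tert-butoxy-2-oxoethyl)-2-ethenyl-9-(furan-2-yl)-7-methyl-6-methylidenenona-2,8-dienoate
Conditions: Ac2O, pyridine, DMAP (cat.), CH2Cl2, 0 °C → rt
Reagents that add atoms: acetic anhydride, CC(=O)OC(C)=O
Why: Acyl transfer to a secondary allylic alcohol without touching C7–O, so the configuration is kept; the tert-butyl ester on C18 cannot be attacked by the C7 hydroxyl while it is free.

Step 17
Reactants: 24 triene acetate
Product: 25 trans-fused cycloadduct, (1R,5S,7S,9R,10R)-7-acetoxy-1-(furan-2-yl)-9-methyl-8-methylidene-Δ3-octalin with CO2tBu on C4, CH2OSitBuMe2 on C5 and CH2CO2tBu on C9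
Conditions: toluene (0.005 M), BHT (10 mol %), 150 °C, sealed tube
Reagents that add atoms: none
Why: Concerted, asynchronous thermal [4+2] cycloaddition of inverse electron demand, in which the C4 ester lowers the LUMO of the diene C5=C4–C3=C2 and the furyl group raises the HOMO of the alkene C10=C1; the closest known reaction type is the intramolecular Diels–Alder reaction of 1,7,9-decatrienes with an ester on the diene. Ring B is the six-membered cycloadduct ring formed by both new bonds (C5–C10 and C2–C1), and ring A is the six-membered ring closed by the tether C6–C9 through the C5–C10 bond (fused mode, tether on a diene terminus). C10 and C1 follow from suprafacial addition to the E-alkene, which keeps C9 and the furyl group trans and so puts H-1 anti to H-10. C5 and the ring fusion follow from the anti transition state, in which the tether on the outside position of C5 folds away from the diene and the furyl group lies endo; this places C19 anti to H-10. The diene face is chosen by the tether: in the chair-like array the C7 acetate is equatorial and C9 holds its methyl group axial, syn to C19, whereas the other face would force the acetate and the CH2CO2tBu arm axial on the side of C19. The step needs trans over cis fusion and one diene face; the E geometry of both π systems, the endo preference of the conjugating furyl group and the two tether stereocentres acting in the same sense are what secure them. The new alkene arises at C3=C4, already conjugated with C18, and high dilution with a radical inhibitor holds back intermolecular reaction of the vinylfuran.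

Step 18
Reactants: 25 cycloadduct
Product: 27 lactone acid, (1R,5S,7S,9R,10R)-7-acetoxy-1-(furan-2-yl)-9-methyl-8-methylidene-3-en-18,19-olide with CH2CO2H on C9, via hydroxy diacid 26 (not isolated)
Conditions: CF3CO2H/CH2Cl2 (1:3), H2O (5 equiv), 0 °C → rt; concentrate from toluene
Reagents that add atoms: none
Why: Acidolysis removes both tert-butyl esters as isobutene and the primary silyl ether; the C19 hydroxyl and the C18 acid sit on adjacent carbons C5/C4 and close the five-membered lactone under the same acid, while the C12 acid cannot form a small-ring lactone.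

Step 19
Reactants: 27 lactone acid
Product: 29 CNP0273675.1, (1R,5S,7S,9R,10R), via mixed trifluoroacetic anhydride 28 (not isolated)
Conditions: (CF3CO)2O (1.2 equiv), CH2Cl2 (0.01 M), 0 °C → rt
Reagents that add atoms: none
Why: Intramolecular Friedel–Crafts acylation of a furan through the mixed anhydride: the acylium ion at C12 can reach only the β-carbon C13, because the equatorial arms on C1 and C9 lie side by side, and the seven-membered ring C closes. The acyl furan formed is deactivated towards further acylation.

## Compound list

1 | methyl 2-methyl-3-oxobutanoate | COC(=O)C(C)C(C)=O | starting material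
2 | L-valine tert-butyl ester | CC(C)[C@H](N)C(=O)OC(C)(C)C | starting material
3 | methyl (2Z)-3-{[(2S)-1-tert-butoxy-3-methyl-1-oxobutan-2-yl]amino}-2-methylbut-2-enoate | COC(=O)/C(C)=C(C)\N[C@@H](C(C)C)C(=O)OC(C)(C)C | intermediate
4 | tert-butyl bromoacetate | BrCC(=O)OC(C)(C)C | starting material
5 | alkylated ketimine, 4-tert-butyl 1-methyl (2S)-2-{N-[(2S)-1-tert-butoxy-3-methyl-1-oxobutan-2-yl]ethanimidoyl}-2-methylbutanedioate | O=C(OC(C)(C)C)C[C@](C(C)=N[C@@H](C(C)C)C(=O)OC(C)(C)C)(C)C(=O)OC | intermediate
6 | 4-tert-butyl 1-methyl (2S)-2-acetyl-2-methylbutanedioate | O=C(OC(C)(C)C)C[C@](C(C)=O)(C)C(=O)OC | intermediate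
7 | 4-tert-butyl 1-methyl (2S)-2-methyl-2-{1-[(trifluoromethylsulfonyl)oxy]ethenyl}butanedioate | O=C(OC(C)(C)C)C[C@](C(=C)OS(=O)(=O)C(F)(F)F)(C)C(=O)OC | intermediate
8 | tert-butyl (3R)-3-(hydroxymethyl)-3-methyl-4-[(trifluoromethylsulfonyl)oxy]pent-4-enoate | O=C(OC(C)(C)C)C[C@](C(=C)OS(=O)(=O)C(F)(F)F)(C)CO | intermediate
9 | tert-butyl (3S)-3-formyl-3-methyl-4-[(trifluoromethylsulfonyl)oxy]pent-4-enoate | O=C(OC(C)(C)C)C[C@](C(=C)OS(=O)(=O)C(F)(F)F)(C)C=O | intermediate
10 | furan-2-ylmethanol | OCc1ccco1 | starting material
11 | diethyl (furan-2-ylmethyl)phosphonate | CCOP(=O)(Cc1ccco1)OCC | intermediate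
12 | tert-butyl (3R,4E)-5-(furan-2-yl)-3-methyl-3-{1-[(trifluoromethylsulfonyl)oxy]ethenyl}pent-4-enoate | O=C(OC(C)(C)C)C[C@](C(=C)OS(=O)(=O)C(F)(F)F)(C)/C=C/c1ccco1 | intermediate
13 | but-2-yne-1,4-diol | OCC#CCO | starting material
14 | 4-{[tert-butyl(dimethyl)silyl]oxy}but-2-yn-1-ol | OCC#CCO[Si](C)(C)C(C)(C)C | intermediate
15 | alkenylmagnesium chelate (five-membered magnesium alkoxide, written halide-free) | C=CC1=C(CO[Si](C)(C)C(C)(C)C)[Mg]OC1 | intermediate
16 | (2Z)-4-{[tert-butyl(dimethyl)silyl]oxy}-2-ethenyl-3-iodobut-2-en-1-ol | OC/C(C=C)=C(\I)CO[Si](C)(C)C(C)(C)C | intermediate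
17 | (2Z)-4-{[tert-butyl(dimethyl)silyl]oxy}-2-ethenyl-3-iodobut-2-enal | O=C/C(C=C)=C(\I)CO[Si](C)(C)C(C)(C)C | intermediate
18 | (2Z)-4-{[tert-butyl(dimethyl)silyl]oxy}-2-ethenyl-3-iodobut-2-enoic acid | OC(=O)/C(C=C)=C(\I)CO[Si](C)(C)C(C)(C)C | intermediate
19 | tert-butyl (2Z)-4-{[tert-butyl(dimethyl)silyl]oxy}-2-ethenyl-3-iodobut-2-enoate | CC(C)(C)OC(=O)/C(C=C)=C(\I)CO[Si](C)(C)C(C)(C)C | intermediate
20 | tert-butyl (2E)-3-({[tert-butyl(dimethyl)silyl]oxy}methyl)-4-(1,3-dioxolan-2-yl)-2-ethenylbut-2-enoate | CC(C)(C)OC(=O)/C(C=C)=C(\CC1OCCO1)CO[Si](C)(C)C(C)(C)C | intermediate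
21 | collidinium N,O-acetal triflate of 20 (C7 bonded to the collidine nitrogen and to OCH2CH2OSiEt3) | CC(C)(C)OC(=O)/C(C=C)=C(\CC(OCCO[Si](CC)(CC)CC)[n+]1c(C)cc(C)cc1C)CO[Si](C)(C)C(C)(C)C.[O-]S(=O)(=O)C(F)(F)F | intermediate
22 | tert-butyl (2E)-3-({[tert-butyl(dimethyl)silyl]oxy}methyl)-2-ethenyl-5-oxopent-2-enoate | CC(C)(C)OC(=O)/C(C=C)=C(\CC=O)CO[Si](C)(C)C(C)(C)C | intermediate
23 | tert-butyl (2E,5S,7R,8E)-3-({[tert-butyl(dimethyl)silyl]oxy}methyl)-7-(2-tert-butoxy-2-oxoethyl)-2-ethenyl-9-(furan-2-yl)-5-hydroxy-7-methyl-6-methylidenenona-2,8-dienoate | C=C([C@@H](O)C/C(CO[Si](C)(C)C(C)(C)C)=C(/C=C)C(=O)OC(C)(C)C)[C@](C)(CC(=O)OC(C)(C)C)/C=C/c1ccco1 | intermediate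
24 | tert-butyl (2E,5S,7R,8E)-5-acetoxy-3-({[tert-butyl(dimethyl)silyl]oxy}methyl)-7-(2-tert-butoxy-2-oxoethyl)-2-ethenyl-9-(furan-2-yl)-7-methyl-6-methylidenenona-2,8-dienoate | C=C([C@@H](OC(C)=O)C/C(CO[Si](C)(C)C(C)(C)C)=C(/C=C)C(=O)OC(C)(C)C)[C@](C)(CC(=O)OC(C)(C)C)/C=C/c1ccco1 | intermediate
25 | trans-fused cycloadduct, (1R,5S,7S,9R,10R), di-tert-butyl ester, C19 silyl ether, C7 acetate | C=C1[C@@H](OC(C)=O)C[C@@]2(CO[Si](C)(C)C(C)(C)C)C(C(=O)OC(C)(C)C)=CC[C@@H](c3ccco3)[C@@H]2[C@@]1(C)CC(=O)OC(C)(C)C | intermediate
26 | hydroxy diacid (C19–OH, C18 and C12 acids free) | C=C1[C@@H](OC(C)=O)C[C@@]2(CO)C(C(=O)O)=CC[C@@H](c3ccco3)[C@@H]2[C@@]1(C)CC(=O)O | intermediate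
27 | lactone acid, (1R,5S,7S,9R,10R), 18,19-olide with C12 carboxylic acid | C=C1[C@@H](OC(C)=O)C[C@@]23COC(=O)C2=CC[C@@H](c2ccco2)[C@@H]3[C@@]1(C)CC(=O)O | intermediate
28 | mixed trifluoroacetic anhydride of 27 | C=C1[C@@H](OC(C)=O)C[C@@]23COC(=O)C2=CC[C@@H](c2ccco2)[C@@H]3[C@@]1(C)CC(=O)OC(=O)C(F)(F)F | intermediate
29 | CNP0273675.1, (1R,5S,7S,9R,10R) | C=C1[C@@H](OC(C)=O)C[C@@]23COC(=O)C2=CC[C@H]2c4occc4C(=O)C[C@]1(C)[C@@H]23 | target

## Step count and weak points

Total step count: 19. Longest linear sequence: 12 steps (steps 8 to 19, from 13).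

**Step 17 (key step).** The diene terminus C5 is fully substituted and C10 sits next to quaternary C9, so the cycloaddition may need a temperature at which other processes compete: a 1,5-hydrogen shift from C19 to C2, migration or loss of the allylic acetate, and leakage into the cis-fused (exo-furyl) pathway. Fallback: carry C18 as the more electrophilic aldehyde, so that the cycloaddition runs at lower temperature. It sets out from 16. Negishi coupling with the same zinc reagent gives the dienol acetal F1. Et3SiOTf/2,4,6-collidine and then water silylate the C18 hydroxyl and free the C7 aldehyde, giving the triethylsilyl ether aldehyde F2. Chromium-mediated coupling with 12 gives the triene alcohol F3, and acetylation the acetate F4. PPTS in MeOH at 0 °C removes the triethylsilyl group only, giving the dienol F5, and MnO2 gives the dienal triene F6. Warming to about 80 °C should give the enal cycloadduct F7, and Pinnick oxidation the acid F8. The acid treatment of step 18 then comes back to the route at 27.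

**Step 2.** The sense and level of induction with an α-halo ester electrophile are uncertain, and N- or O-alkylation of the enamine anion could compete. Fallback: direct alkylation of 1 with 4 under a chiral N-spiro binaphthyl quaternary ammonium bromide (solid K2CO3, toluene, low temperature). Stereocontrol then comes from a catalytic ion pair instead of a covalent auxiliary. It sets out from 1 and 4, returns at 6 and makes no new compound (F0).

**Step 15.** Facial control at C7 may be eroded by the neighbouring C9 centre. Oxidative addition to the hindered triflate may be slow. The amine base may move the alkene of 22 into conjugation. Fallback: ligand-free coupling (CrCl2, NiCl2 cat., DMF), separation of 23 from the (7R)-epimeric alcohol F9, and Mitsunobu esterification of F9 with acetic acid (PPh3, DIAD), which inverts C7 and returns at 24.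

**Step 14.** The silyl triflate may attack the conjugated tert-butyl ester or the silyl ether, and the β,γ-unsaturated aldehyde may isomerise on handling. Fallback: from 19, Stille coupling with (Z)-tributyl(2-ethoxyvinyl)stannane gives the dienyl enol ether F10, and hydrolysis with oxalic acid on wet silica returns at 22.

**Step 18.** Protonation of the exocyclic alkene, solvolysis of the allylic acetate or tert-butylation of the furan may accompany the acidolysis. Fallback: from 25, HF·pyridine gives the C19 alcohol F11. Me3SiOTf/2,6-lutidine then turns both tert-butyl esters into silyl esters, and aqueous work-up with lactonisation returns at 27.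

**Step 19.** Excess anhydride may trifluoroacetylate the free furan α-position C15, and intermolecular acylation may compete with the seven-membered closure. Fallback: from 27, 1-chloro-N,N,2-trimethylprop-1-en-1-amine gives the acid chloride F12, and SnCl4 in CH2Cl2 at −78 °C under high dilution, with no external acylating agent present, returns at 29.

## Further compounds

F1 | step 17 | (2E)-3-({[tert-butyl(dimethyl)silyl]oxy}methyl)-4-(1,3-dioxolan-2-yl)-2-ethenylbut-2-en-1-ol | OC/C(C=C)=C(\CC1OCCO1)CO[Si](C)(C)C(C)(C)C
F2 | step 17 | (3E)-3-({[tert-butyl(dimethyl)silyl]oxy}methyl)-4-{[(triethylsilyl)oxy]methyl}hexa-3,5-dienal | CC[Si](CC)(CC)OC/C(C=C)=C(\CC=O)CO[Si](C)(C)C(C)(C)C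
F3 | step 17 | (7S,9R)-triene alcohol with C18 as CH2OSiEt3 | C=C([C@@H](O)C/C(CO[Si](C)(C)C(C)(C)C)=C(/C=C)CO[Si](CC)(CC)CC)[C@](C)(CC(=O)OC(C)(C)C)/C=C/c1ccco1
F4 | step 17 | (7S,9R)-triene acetate with C18 as CH2OSiEt3 | C=C([C@@H](OC(C)=O)C/C(CO[Si](C)(C)C(C)(C)C)=C(/C=C)CO[Si](CC)(CC)CC)[C@](C)(CC(=O)OC(C)(C)C)/C=C/c1ccco1
F5 | step 17 | (7S,9R)-triene acetate with C18 as CH2OH | C=C([C@@H](OC(C)=O)C/C(CO[Si](C)(C)C(C)(C)C)=C(/C=C)CO)[C@](C)(CC(=O)OC(C)(C)C)/C=C/c1ccco1
F6 | step 17 | (7S,9R)-dienal triene (C18 aldehyde) | C=C([C@@H](OC(C)=O)C/C(CO[Si](C)(C)C(C)(C)C)=C(/C=C)C=O)[C@](C)(CC(=O)OC(C)(C)C)/C=C/c1ccco1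
F7 | step 17 | (1R,5S,7S,9R,10R)-cycloadduct with C18 aldehyde | C=C1[C@@H](OC(C)=O)C[C@@]2(CO[Si](C)(C)C(C)(C)C)C(C=O)=CC[C@@H](c3ccco3)[C@@H]2[C@@]1(C)CC(=O)OC(C)(C)C
F8 | step 17 | (1R,5S,7S,9R,10R)-cycloadduct with C18 carboxylic acid | C=C1[C@@H](OC(C)=O)C[C@@]2(CO[Si](C)(C)C(C)(C)C)C(C(=O)O)=CC[C@@H](c3ccco3)[C@@H]2[C@@]1(C)CC(=O)OC(C)(C)C
F0 | step 2 | none | none
F9 | step 15 | (7R,9R)-epimer of triene alcohol 23 | C=C([C@H](O)C/C(CO[Si](C)(C)C(C)(C)C)=C(/C=C)C(=O)OC(C)(C)C)[C@](C)(CC(=O)OC(C)(C)C)/C=C/c1ccco1
F10 | step 14 | tert-butyl (2E,4Z)-3-({[tert-butyl(dimethyl)silyl]oxy}methyl)-5-ethoxy-2-ethenylpenta-2,4-dienoate | CC(C)(C)OC(=O)/C(C=C)=C(\C=C/OCC)CO[Si](C)(C)C(C)(C)C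
F11 | step 18 | cycloadduct with free C19 hydroxyl (di-tert-butyl ester) | C=C1[C@@H](OC(C)=O)C[C@@]2(CO)C(C(=O)OC(C)(C)C)=CC[C@@H](c3ccco3)[C@@H]2[C@@]1(C)CC(=O)OC(C)(C)C
F12 | step 19 | acid chloride of lactone acid 27 | C=C1[C@@H](OC(C)=O)C[C@@]23COC(=O)C2=CC[C@@H](c2ccco2)[C@@H]3[C@@]1(C)CC(=O)Cl
A1 | alternative 1 | 7-deacetyl target (C7 alcohol) | C=C1[C@@H](O)C[C@@]23COC(=O)C2=CC[C@H]2c4occc4C(=O)C[C@]1(C)[C@@H]23
A2 | alternative 1 | 7,8-seco iodo aldehyde (C8 alkenyl iodide, C7 aldehyde) | O=CC[C@@]12COC(=O)C1=CC[C@H]1c3occc3C(=O)C[C@@](C)(C(I)=C)[C@@H]12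
A3 | alternative 2 | trans-decalin lactone acetate with furyl group on C1 and methyl ester arm on C9 | C=C1[C@@H](OC(C)=O)C[C@@]23COC(=O)C2=CC[C@@H](c2ccco2)[C@@H]3[C@@]1(C)CC(=O)OC
A4 | alternative 2 | ring A phenylselenocarbonate with C5 ethynyl and C10 1-(furan-2-yl)vinyl groups | C=C1[C@@H](OC(C)=O)C[C@](C#C)(COC(=O)[Se]c2ccccc2)[C@H](C(=C)c2ccco2)[C@@]1(C)CC(=O)OC
A5 | alternative 3 | C12 1,3-dithiolane of the target | C=C1[C@@H](OC(C)=O)C[C@@]23COC(=O)C2=CC[C@H]2c4occc4C4(SCCS4)C[C@]1(C)[C@@H]23
A6 | alternative 3 | dienyl lactone (C1=C2, C3=C4) with furan-3-yl dithiolane arm on C9 | C=C1[C@@H](OC(C)=O)C[C@@]23COC(=O)C2=CC=C[C@@H]3[C@@]1(C)CC1(SCCS1)c1ccoc1
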